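**Plan**
1. Cuts: remove five benzyl groups. Cut C4–C4a and C4''–C4a'' together (both rings C) back to a (2S,3R)-2,3-bis[aryl(aryloxy)methyl]succinic acid. Then cut O1–C2 and O1''–C2'', then C3''–C2'', then C3–C2, arriving at a succinic half ester, two benzaldehydes and one phenol.
2. Enabling feature: in each unit ring A carries O1, O5 and O7 in a 1,3,5 pattern. Before closure the two ring carbons ortho to O1 (future C4a and C8, C4a'' and C8'') are equivalent, all three oxygens activate each of them, and closure onto C4 (C4'') makes a six-membered ring.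
3. Forward order: the C2–C3 aldol closes a γ-lactone (oxygen on C2 to C4''), which is the template for the C3''–C2'' aldol. Both carbonyls are then parked as CH2OSi groups and the two aryl ethers are installed one after the other, which rules out relactonisation, β-elimination and tetrahydrofuran closure. Reoxidation gives the diacid, both rings C close in one operation, and hydrogenolysis ends the route.
4. Stereochemistry: C3 and C2 come from an Evans syn aldol with (S)-4-benzyloxazolidinone. C3'' comes from attack on the lactone enolate anti to the C3 carboxylate, and C2'' from the closed anti-selective transition state. Both carbinols (S,S) are inverted by Mitsunobu displacement to (R,R), giving 2,3-trans unit 1 (2R,3S) and 2'',3''-cis unit 2 (2''R,3''R).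

Key step: step 13

Remark on names: the target's locants are used for the same carbons in every intermediate. Open-chain compounds share the chain Ar1–C2H(X)–C3H(C4)–C3''H(C4'')–C2''H(Y)–Ar2, with Ar1 = 4-methoxyphenyl, Ar2 = 4-(benzyloxy)phenyl and ArO = 3,5-bis(benzyloxy)phenoxy.
Assumption: in the key step unit 1 (the trans unit) is drawn as closing first. The order of the two closures does not change the product.

**Step 1**
Reactants: 1 (S)-4-benzyl-1,3-oxazolidin-2-one; 2 methyl 4-chloro-4-oxobutanoate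
Product: 3 methyl 4-[(4S)-4-benzyl-2-oxo-1,3-oxazolidin-3-yl]-4-oxobutanoate
Conditions: Et3N, 4-(dimethylamino)pyridine (cat.), CH2Cl2, 0 °C → rt
Reagents that add atoms: none
Why: N-acylation of an oxazolidinone by an acid chloride under amine/4-(dimethylamino)pyridine catalysis is routine and touches no stereocentre.

**Step 2**
Reactants: 3 succinate imide; 4 4-methoxybenzaldehyde
Product: 6 (4S)-4-benzyl-3-{[(2S,3S)-2-(4-methoxyphenyl)-5-oxooxolan-3-yl]carbonyl}-1,3-oxazolidin-2-one (trans lactone), via open-chain syn aldol 5 (not isolated)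
Conditions: Bu2BOTf, i-Pr2NEt, CH2Cl2, 0 °C; 4, −78 → 0 °C; H2O2, MeOH, pH 7 buffer, 0 °C; pyridinium p-toluenesulfonate (cat.), CH2Cl2, rt
Reagents that add atoms: none
Why: In this Evans syn aldol, soft enolisation of the imide to the Z boron enolate and a Zimmerman–Traxler chair on the face left open by the auxiliary benzyl group set C3 (S) and C2 (S), and the C2 oxygen then closes on the methyl ester to the trans γ-lactone (aldol–lactonisation known for succinate imides), masking that oxygen and C4'' together.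

**Step 3**
Reactants: 6 lactone imide
Product: 8 (2S,3S)-2-(4-methoxyphenyl)-5-oxooxolane-3-carboxylic acid, via peroxy acid 7 (not isolated)
Conditions: LiOH, H2O2, THF–H2O, 0 °C; Na2SO3; HCl to pH 2
Reagents that add atoms: hydrogen peroxide, OO
Why: In this standard hydroperoxide cleavage of an N-acyloxazolidinone the exocyclic carbonyl is attacked selectively, sulfite reduces the peracid, any lactone opened by hydroxide recloses on acidification, and C2 and C3 are untouched.

**Step 4**
Reactants: 8 lactone acid; 9 4-(benzyloxy)benzaldehyde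
Product: 12 (2S,3S,4R)-4-{(S)-[4-(benzyloxy)phenyl](triethylsilyloxy)methyl}-2-(4-methoxyphenyl)-5-oxooxolane-3-carboxylic acid, via aldol adduct 10 (not isolated), via bis(triethylsilyl) derivative 11 (not isolated)
Conditions: LiN(SiMe3)2 (2.3 equiv), THF, −78 °C; 9; Et3SiCl (3 equiv), −78 → 0 °C; aq. NaH2PO4
Reagents that add atoms: chlorotriethylsilane, CC[Si](Cl)(CC)CC
Why: This is a lactone enolate aldol on the carboxylate–enolate dianion (the species used to alkylate paraconic acids), in which the carboxylate keeps C3–H from being removed and so blocks Stobbe-type ring opening, the aldehyde adds to the face anti to it (C3'' R, trans), the ring-locked E enolate in a closed chair should favour the anti aldol (C2'' S), and silylation of the aldolate stops retro-aldol and marks this oxygen for later release, the minor C2'' epimer being removed by chromatography.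

**Step 5**
Reactants: 12 silyl ether lactone acid
Product: 13 (2R,3S)-2-[(S)-hydroxy(4-methoxyphenyl)methyl]-3-{(S)-[4-(benzyloxy)phenyl](triethylsilyloxy)methyl}butane-1,4-diol
Conditions: LiAlH4, THF, 0 °C → rt; Na2SO4·10H2O
Reagents that add atoms: none
Why: Hydride reduction turns lactone and carboxylate into primary alcohols and frees the C2 hydroxyl, removing the two carbonyls that would cause relactonisation and β-elimination during ether formation, while silyl and benzyl ethers and all four stereocentres are inert.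

**Step 6**
Reactants: 13 triol
Product: 14 chain compound X = OH; Y = OSiEt3; C4 = C4'' = CH2OSiMe2t-Bu; (2S,3R,3''S,2''S)
Conditions: t-BuMe2SiCl (2.1 equiv), imidazole, CH2Cl2, 0 °C
Reagents that add atoms: tert-butylchlorodimethylsilane, CC(C)(C)[Si](C)(C)Cl
Why: Sterically selective silylation, since primary alcohols react far faster than the hindered secondary benzylic one, so only the C2 hydroxyl stays free.

**Step 7**
Reactants: 14 C2 alcohol; 15 3,5-bis(benzyloxy)phenol
Product: 16 chain compound X = OAr; Y = OSiEt3; C4 = C4'' = CH2OSiMe2t-Bu; (2R,3R,3''S,2''S)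
Conditions: PPh3, DIAD (added last), toluene, 0 °C → rt
Reagents that add atoms: none
Why: In this Mitsunobu aryl ether synthesis the phenoxide displaces the alkoxyphosphonium group by SN2 with inversion (C2 S to R), the substrate has no acidic α-hydrogen for elimination and no free hydroxyl that could close a tetrahydrofuran, and a non-polar solvent at low temperature holds back ionisation of the 4-methoxybenzylic centre.

**Step 8**
Reactants: 16 mono(aryl ether)
Product: 17 chain compound X = OAr; Y = OH; C4 = C4'' = CH2OSiMe2t-Bu; (2R,3R,3''S,2''S)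
Conditions: HF·pyridine, pyridine, THF, 0 °C
Reagents that add atoms: none
Why: Selective desilylation, because a secondary triethylsilyl ether falls to buffered HF·pyridine much faster than primary tert-butyldimethylsilyl ethers, and the buffered medium does not ionise the benzylic aryl ether.

**Step 9**
Reactants: 17 C2'' alcohol; 15 3,5-bis(benzyloxy)phenol
Product: 18 chain compound X = Y = OAr; C4 = C4'' = CH2OSiMe2t-Bu; (2R,3R,3''S,2''R)
Conditions: PPh3, DIAD (added last), toluene, 0 °C → rt
Reagents that add atoms: none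
Why: A second Mitsunobu aryl ether synthesis inverts C2'' (S to R) and so creates the syn ether that becomes the cis unit, the only hydroxyl in the molecule being the one that reacts.

**Step 10**
Reactants: 18 bis(aryl ether)
Product: 19 chain compound X = Y = OAr; C4 = C4'' = CH2OH; (2R,3R,3''S,2''R)
Conditions: Bu4NF, THF, 0 °C → rt
Reagents that add atoms: none
Why: Fluoride cleavage of primary silyl ethers is safe here because the substrate has no carbonyl group and thus no base-sensitive site.

**Step 11**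
Reactants: 19 diol
Product: 20 chain compound X = Y = OAr; C4 = C4'' = CHO; (2R,3S,3''R,2''R)
Conditions: Dess–Martin periodinane (3 equiv), NaHCO3, CH2Cl2, 0 °C → rt; used crude
Reagents that add atoms: none
Why: In this buffered Dess–Martin oxidation an excess of reagent engages both hydroxyls at once so that the dialdehyde should form rather than a lactol, and the neutral medium spares the β-aryloxy aldehydes from loss of phenol and from epimerisation at C3 and C3''.

**Step 12**
Reactants: 20 dialdehyde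
Product: 21 (2S,3R)-2-{(R)-[3,5-bis(benzyloxy)phenoxy](4-methoxyphenyl)methyl}-3-{(R)-[3,5-bis(benzyloxy)phenoxy][4-(benzyloxy)phenyl]methyl}butanedioic acid
Conditions: NaClO2, NaH2PO4, 2-methylbut-2-ene (large excess), t-BuOH–THF–H2O, 0 °C
Reagents that add atoms: sodium chlorite, [Na+].[O-]Cl=O
Why: Pinnick oxidation converts aldehydes to acids in weakly acidic buffer without enolisation, and the alkene traps hypochlorous acid before it can chlorinate the phloroglucinol rings.

**Step 13**
Reactants: 21 diacid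
Product: 25 penta-O-benzylsikokianin B, via cis-succinic anhydride 22 (not isolated), via unit-1 flavanone acid 23 (not isolated), via trifluoroacetic mixed anhydride 24 (not isolated)
Conditions: (CF3CO)2O (3 equiv), CH2Cl2, −10 → 0 °C; cold aq. NaHCO3
Reagents that add atoms: none
Why: The reagent should first dehydrate the 1,4-diacid to anhydride 22, whose protonated C4 carbonyl (or the acyl trifluoroacetate in equilibrium with it) is attacked by the ring A carbon ortho to O1 in an electrophilic aromatic substitution, and rearomatisation releases acid 23, which more reagent converts into 24 for the same event at C4''. The closest known reaction is the trifluoroacetic anhydride mediated Friedel–Crafts cyclisation of 3-aryloxypropanoic acids to chroman-4-ones. Each ring C closes in 6-exo-trig mode through C4a–C8a–O1–C2–C3–C4 (and the double-primed set). No stereocentre is formed, and C2, C3, C3'' and C2'' take part in no bond that changes. Regioselectivity does not arise, because the two carbons ortho to O1 are equivalent and the third ring carbon cannot reach the acyl group. Acylation must outrun ionisation of the benzylic C2–O1 and C2''–O1'' bonds, enolisation of the new ketones and C-trifluoroacetylation of ring A, which is secured by the triply oxygen-activated ring placed for six-membered ring closure onto the acyl carbon, the electron-withdrawing acyl groups beside both benzylic carbons, a small excess of reagent and a temperature at or below 0 °C.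

**Step 14**
Reactants: 25 penta-O-benzylsikokianin B
Product: 26 sikokianin B
Conditions: H2 (1 atm), 10% Pd/C, EtOAc–MeOH, rt
Reagents that add atoms: none
Why: Hydrogenolysis of aryl benzyl ethers under neutral conditions is faster than cleavage of the C2–O1 bonds or reduction of the hydrogen-bonded ketones and uses neither acid nor base, so the enolisable C3 and C3'' (cis unit included) keep their configuration.

**Compound list**

1 | (S)-4-benzyl-1,3-oxazolidin-2-one | O=C1N[C@@H](Cc2ccccc2)CO1 | starting material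
2 | methyl 4-chloro-4-oxobutanoate | COC(=O)CCC(=O)Cl | starting material
3 | methyl 4-[(4S)-4-benzyl-2-oxo-1,3-oxazolidin-3-yl]-4-oxobutanoate | COC(=O)CCC(=O)N1[C@@H](Cc2ccccc2)COC1=O | intermediate
4 | 4-methoxybenzaldehyde | COc1ccc(C=O)cc1 | starting material
5 | methyl (3S,4S)-3-{[(4S)-4-benzyl-2-oxo-1,3-oxazolidin-3-yl]carbonyl}-4-hydroxy-4-(4-methoxyphenyl)butanoate (open syn aldol, not isolated) | COc1ccc([C@@H](O)[C@H](CC(=O)OC)C(=O)N2[C@@H](Cc3ccccc3)COC2=O)cc1 | intermediate
6 | (4S)-4-benzyl-3-{[(2S,3S)-2-(4-methoxyphenyl)-5-oxooxolan-3-yl]carbonyl}-1,3-oxazolidin-2-one | COc1ccc([C@H]2OC(=O)C[C@@H]2C(=O)N2[C@@H](Cc3ccccc3)COC2=O)cc1 | intermediate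
7 | (2S,3S)-2-(4-methoxyphenyl)-5-oxooxolane-3-carboperoxoic acid (not isolated) | COc1ccc([C@H]2OC(=O)C[C@@H]2C(=O)OO)cc1 | intermediate
8 | (2S,3S)-2-(4-methoxyphenyl)-5-oxooxolane-3-carboxylic acid | COc1ccc([C@H]2OC(=O)C[C@@H]2C(=O)O)cc1 | intermediate
9 | 4-(benzyloxy)benzaldehyde | O=Cc1ccc(OCc2ccccc2)cc1 | starting material
10 | (2S,3S,4R)-4-{(S)-[4-(benzyloxy)phenyl](hydroxy)methyl}-2-(4-methoxyphenyl)-5-oxooxolane-3-carboxylic acid (in the flask as its dilithium salt, not isolated) | COc1ccc([C@H]2OC(=O)[C@@H]([C@H](O)c3ccc(OCc4ccccc4)cc3)[C@@H]2C(=O)O)cc1 | intermediate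
11 | triethylsilyl ester of 12 (not isolated) | COc1ccc([C@H]2OC(=O)[C@@H]([C@H](O[Si](CC)(CC)CC)c3ccc(OCc4ccccc4)cc3)[C@@H]2C(=O)O[Si](CC)(CC)CC)cc1 | intermediate
12 | (2S,3S,4R)-4-{(S)-[4-(benzyloxy)phenyl](triethylsilyloxy)methyl}-2-(4-methoxyphenyl)-5-oxooxolane-3-carboxylic acid | COc1ccc([C@H]2OC(=O)[C@@H]([C@H](O[Si](CC)(CC)CC)c3ccc(OCc4ccccc4)cc3)[C@@H]2C(=O)O)cc1 | intermediate
13 | (2R,3S)-2-[(S)-hydroxy(4-methoxyphenyl)methyl]-3-{(S)-[4-(benzyloxy)phenyl](triethylsilyloxy)methyl}butane-1,4-diol | COc1ccc([C@@H](O)[C@@H](CO)[C@@H](CO)[C@H](O[Si](CC)(CC)CC)c2ccc(OCc3ccccc3)cc2)cc1 | intermediate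
14 | chain compound, X = OH, Y = OSiEt3, C4 = C4'' = CH2OSiMe2t-Bu, (2S,3R,3''S,2''S) | COc1ccc([C@@H](O)[C@@H](CO[Si](C)(C)C(C)(C)C)[C@@H](CO[Si](C)(C)C(C)(C)C)[C@H](O[Si](CC)(CC)CC)c2ccc(OCc3ccccc3)cc2)cc1 | intermediate
15 | 3,5-bis(benzyloxy)phenol | Oc1cc(OCc2ccccc2)cc(OCc2ccccc2)c1 | starting material
16 | chain compound, X = OAr, Y = OSiEt3, C4 = C4'' = CH2OSiMe2t-Bu, (2R,3R,3''S,2''S) | COc1ccc([C@H](Oc2cc(OCc3ccccc3)cc(OCc3ccccc3)c2)[C@@H](CO[Si](C)(C)C(C)(C)C)[C@@H](CO[Si](C)(C)C(C)(C)C)[C@H](O[Si](CC)(CC)CC)c2ccc(OCc3ccccc3)cc2)cc1 | intermediate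
17 | chain compound, X = OAr, Y = OH, C4 = C4'' = CH2OSiMe2t-Bu, (2R,3R,3''S,2''S) | COc1ccc([C@H](Oc2cc(OCc3ccccc3)cc(OCc3ccccc3)c2)[C@@H](CO[Si](C)(C)C(C)(C)C)[C@@H](CO[Si](C)(C)C(C)(C)C)[C@H](O)c2ccc(OCc3ccccc3)cc2)cc1 | intermediate
18 | chain compound, X = Y = OAr, C4 = C4'' = CH2OSiMe2t-Bu, (2R,3R,3''S,2''R) | COc1ccc([C@H](Oc2cc(OCc3ccccc3)cc(OCc3ccccc3)c2)[C@@H](CO[Si](C)(C)C(C)(C)C)[C@@H](CO[Si](C)(C)C(C)(C)C)[C@@H](Oc2cc(OCc3ccccc3)cc(OCc3ccccc3)c2)c2ccc(OCc3ccccc3)cc2)cc1 | intermediate
19 | chain compound, X = Y = OAr, C4 = C4'' = CH2OH, (2R,3R,3''S,2''R) | COc1ccc([C@H](Oc2cc(OCc3ccccc3)cc(OCc3ccccc3)c2)[C@@H](CO)[C@@H](CO)[C@@H](Oc2cc(OCc3ccccc3)cc(OCc3ccccc3)c2)c2ccc(OCc3ccccc3)cc2)cc1 | intermediate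
20 | chain compound, X = Y = OAr, C4 = C4'' = CHO, (2R,3S,3''R,2''R) | COc1ccc([C@H](Oc2cc(OCc3ccccc3)cc(OCc3ccccc3)c2)[C@@H](C=O)[C@@H](C=O)[C@@H](Oc2cc(OCc3ccccc3)cc(OCc3ccccc3)c2)c2ccc(OCc3ccccc3)cc2)cc1 | intermediate
21 | (2S,3R)-2-{(R)-[3,5-bis(benzyloxy)phenoxy](4-methoxyphenyl)methyl}-3-{(R)-[3,5-bis(benzyloxy)phenoxy][4-(benzyloxy)phenyl]methyl}butanedioic acid (key-step precursor) | COc1ccc([C@H](Oc2cc(OCc3ccccc3)cc(OCc3ccccc3)c2)[C@@H](C(=O)O)[C@@H](C(=O)O)[C@@H](Oc2cc(OCc3ccccc3)cc(OCc3ccccc3)c2)c2ccc(OCc3ccccc3)cc2)cc1 | intermediate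
22 | cyclic anhydride of 21, the two side chains cis on the five-membered ring (not isolated) | COc1ccc([C@H](Oc2cc(OCc3ccccc3)cc(OCc3ccccc3)c2)[C@H]2C(=O)OC(=O)[C@H]2[C@@H](Oc2cc(OCc3ccccc3)cc(OCc3ccccc3)c2)c2ccc(OCc3ccccc3)cc2)cc1 | intermediate
23 | acid with ring C of unit 1 closed (2R,3S-trans flavanone) and unit 2 still open (not isolated) | COc1ccc([C@@H]2Oc3cc(OCc4ccccc4)cc(OCc4ccccc4)c3C(=O)[C@H]2[C@@H](C(=O)O)[C@@H](Oc2cc(OCc3ccccc3)cc(OCc3ccccc3)c2)c2ccc(OCc3ccccc3)cc2)cc1 | intermediate
24 | mixed anhydride of 23 and trifluoroacetic acid (not isolated) | COc1ccc([C@@H]2Oc3cc(OCc4ccccc4)cc(OCc4ccccc4)c3C(=O)[C@H]2[C@@H](C(=O)OC(=O)C(F)(F)F)[C@@H](Oc2cc(OCc3ccccc3)cc(OCc3ccccc3)c2)c2ccc(OCc3ccccc3)cc2)cc1 | intermediate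
25 | penta-O-benzylsikokianin B, (2R,3S,2''R,3''R) (key-step product) | COc1ccc([C@@H]2Oc3cc(OCc4ccccc4)cc(OCc4ccccc4)c3C(=O)[C@H]2[C@H]2C(=O)c3c(OCc4ccccc4)cc(OCc4ccccc4)cc3O[C@H]2c2ccc(OCc4ccccc4)cc2)cc1 | intermediate
26 | sikokianin B, (2R,3S,2''R,3''R) | COc1ccc([C@@H]2Oc3cc(O)cc(O)c3C(=O)[C@H]2[C@H]2C(=O)c3c(O)cc(O)cc3O[C@H]2c2ccc(O)cc2)cc1 | target

**Step count**
Total steps: 14. Longest linear sequence: 14 steps (from 1 and 2 to 26).

**Steps most likely to fail**

**Step 13.**
- What may go wrong: the liberated acid may ionise the 4-alkoxybenzylic C–O bonds, which would scramble C2 or C2'' or lose phenol.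
- The reaction may also stall at the cyclic anhydride, ring A may be trifluoroacetylated, or acid-promoted enolisation at C3'' may turn the cis unit into the trans one.
- Fallback: the same two bonds are made with reversed polarity and without acid, by a Parham cycliacylation. It sets out from 14 and returns at 25.
- Phenol 15 is iodinated ortho to the hydroxyl (N-iodosuccinimide, CH2Cl2, 0 °C) to 3,5-bis(benzyloxy)-2-iodophenol F1.
- F1 replaces 15 in the operations of steps 7 to 12. These give in turn the mono(iodoaryl) ether F2, the C2'' alcohol F3, the bis(iodoaryl) ether F4, the diol F5, the dialdehyde F6 and the diiodo diacid F7.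
- n-BuLi (4.4 equiv, THF, −100 °C) deprotonates both acids and exchanges both iodines. Each aryllithium then adds to the neighbouring lithium carboxylate.
- The gem-diolates persist until the cold quench, so the enolisable ketones of 25 appear only on work-up.

**Step 9** (step 7 is the same reaction type on a less crowded centre).
- What may go wrong: slow SN2 displacement at the hindered C2'' may let ionisation of the 4-benzyloxybenzylic phosphonium species compete, which loses the inversion. Elimination towards the styrene is the other risk.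
- Fallback: the oxygen is arylated instead of the carbon being substituted, so that the carbinol C–O bond is never broken. It sets out from 17 and returns at 18.
- Dess–Martin oxidation gives the aryl ketone F8.
- Corey–Bakshi–Shibata reduction follows, using the appropriate 2-methyl-CBS-oxazaborolidine enantiomer and BH3·SMe2 in THF at −20 °C, with the aryl group taken as the larger substituent. It should give the (2''R) alcohol F9.
- An Ullmann-type coupling of F9 with 1,3-bis(benzyloxy)-5-iodobenzene then forms the ether with retention. Conditions are CuI, 3,4,7,8-tetramethyl-1,10-phenanthroline and Cs2CO3 in toluene at 90 °C.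

**Step 4.**
- What may go wrong: facial selectivity at the aldehyde carbon may be poor, so that C2'' is formed as a mixture while C3'' is still set trans.
- Fallback: C2'' is set by a catalyst instead of the aldol transition state. It sets out from 8 and returns at 12.
- The aldol is quenched without chlorosilane, giving 10 together with its C2'' epimer F10.
- Dess–Martin oxidation of the mixture converges on the β-keto lactone acid F11, in which C3'' rests in the more stable trans arrangement.
- Noyori transfer hydrogenation (RuCl(p-cymene)[(S,S)-TsDPEN], HCO2H–Et3N, CH2Cl2, rt) should deliver the (S) carbinol 10.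
- Et3SiCl with imidazole, followed by aqueous work-up (through 11), gives 12.

**Further compounds**

F1 | step 13 | 3,5-bis(benzyloxy)-2-iodophenol | Oc1cc(OCc2ccccc2)cc(OCc2ccccc2)c1I
F2 | step 13 | mono(iodoaryl) ether, analogue of 16 with 3,5-bis(benzyloxy)-2-iodophenoxy on C2, (2R,3R,3''S,2''S) | COc1ccc([C@H](Oc2cc(OCc3ccccc3)cc(OCc3ccccc3)c2I)[C@@H](CO[Si](C)(C)C(C)(C)C)[C@@H](CO[Si](C)(C)C(C)(C)C)[C@H](O[Si](CC)(CC)CC)c2ccc(OCc3ccccc3)cc2)cc1
F3 | step 13 | C2'' alcohol, analogue of 17 | COc1ccc([C@H](Oc2cc(OCc3ccccc3)cc(OCc3ccccc3)c2I)[C@@H](CO[Si](C)(C)C(C)(C)C)[C@@H](CO[Si](C)(C)C(C)(C)C)[C@H](O)c2ccc(OCc3ccccc3)cc2)cc1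
F4 | step 13 | bis(iodoaryl) ether, analogue of 18 | COc1ccc([C@H](Oc2cc(OCc3ccccc3)cc(OCc3ccccc3)c2I)[C@@H](CO[Si](C)(C)C(C)(C)C)[C@@H](CO[Si](C)(C)C(C)(C)C)[C@@H](Oc2cc(OCc3ccccc3)cc(OCc3ccccc3)c2I)c2ccc(OCc3ccccc3)cc2)cc1
F5 | step 13 | diol, analogue of 19 | COc1ccc([C@H](Oc2cc(OCc3ccccc3)cc(OCc3ccccc3)c2I)[C@@H](CO)[C@@H](CO)[C@@H](Oc2cc(OCc3ccccc3)cc(OCc3ccccc3)c2I)c2ccc(OCc3ccccc3)cc2)cc1
F6 | step 13 | dialdehyde, analogue of 20 | COc1ccc([C@H](Oc2cc(OCc3ccccc3)cc(OCc3ccccc3)c2I)[C@@H](C=O)[C@@H](C=O)[C@@H](Oc2cc(OCc3ccccc3)cc(OCc3ccccc3)c2I)c2ccc(OCc3ccccc3)cc2)cc1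
F7 | step 13 | diiodo diacid, analogue of 21 | COc1ccc([C@H](Oc2cc(OCc3ccccc3)cc(OCc3ccccc3)c2I)[C@@H](C(=O)O)[C@@H](C(=O)O)[C@@H](Oc2cc(OCc3ccccc3)cc(OCc3ccccc3)c2I)c2ccc(OCc3ccccc3)cc2)cc1
F8 | step 9 | aryl ketone from 17 (C2'' = C=O) | COc1ccc([C@H](Oc2cc(OCc3ccccc3)cc(OCc3ccccc3)c2)[C@@H](CO[Si](C)(C)C(C)(C)C)[C@@H](CO[Si](C)(C)C(C)(C)C)C(=O)c2ccc(OCc3ccccc3)cc2)cc1
F9 | step 9 | (2''R) alcohol, C2'' epimer of 17 | COc1ccc([C@H](Oc2cc(OCc3ccccc3)cc(OCc3ccccc3)c2)[C@@H](CO[Si](C)(C)C(C)(C)C)[C@@H](CO[Si](C)(C)C(C)(C)C)[C@@H](O)c2ccc(OCc3ccccc3)cc2)cc1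
F10 | step 4 | C2'' epimer of 10 (R carbinol) | COc1ccc([C@H]2OC(=O)[C@@H]([C@@H](O)c3ccc(OCc4ccccc4)cc3)[C@@H]2C(=O)O)cc1
F11 | step 4 | (2S,3S,4R)-4-[4-(benzyloxy)benzoyl]-2-(4-methoxyphenyl)-5-oxooxolane-3-carboxylic acid | COc1ccc([C@H]2OC(=O)[C@@H](C(=O)c3ccc(OCc4ccccc4)cc3)[C@@H]2C(=O)O)cc1
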